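At 8.00 h, 61.9% of the substrate was still free in the winter run and 60.8% in the dusk run, the meeting heard, on solid reagent charges of 0.84 M and 1.3 M.

| flask | substrate | solid reagent | remark | time |
|---|---|---|---|---|
| winter | 0.40 M | 0.84 M | run made earlier |  |
| dusk | 0.40 M | 1.3 M | run made earlier |  |
| east | 0.40 M | 0.600 M |  | 8.0 h |
| west | 0.40 M | 0.600 M |  | 12 h |

| run | time / h | target / % | substrate / % | intermediate B / % | side product / % |
|---|---|---|---|---|---|
| winter | 1.33 | 1.3 | 93.1 | 1.2 | 0.8 |
| winter | 2.50 | 4.0 | 88.2 | 7.0 | 0.4 |
| winter | 4.00 | 7.9 | 78.3 | 6.0 | 2.4 |
| winter | 5.00 | 8.9 | 71.7 | 6.5 | 2.5 |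
| winter | 6.00 | 12.4 | 65.9 | 7.1 | 5.7 |
| winter | 8.00 | 18.4 | 61.9 | 7.0 | 6.6 |
| dusk | 0.500 | 0 | 99.2 | 0.3 | 0 |
| dusk | 1.50 | 1.0 | 92.5 | 1.8 | 1.2 |
| dusk | 3.00 | 4.0 | 83.3 | 4.7 | 2.2 |
| dusk | 4.00 | 6.6 | 77.2 | 5.2 | 4.4 |
| dusk | 6.00 | 15.4 | 68.5 | 7.4 | 4.8 |
| dusk | 8.00 | 19.6 | 60.8 | 7.9 | 6.6 |

(standard deviation of a reading: 1 percentage point)

- a species is counted by the substrate in it: one side product counts as two
- given per volume of solution although it is solid: solid reagent
- the numbers in the tables scatter with a standard deviation of 1 percentage point
- at the start none of the solid reagent is in solution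
- a reading of substrate is of its free form alone

- which of these there is most of at the end, counted by the substrate in it, east (intermediate B / side product / substrate / target)
- which of these there is most of at the end, counted by the substrate in it, west (intermediate B / side product / substrate / target)
- amount of the one of these that there is most of at the end, in percent of the substrate charged, east
- amount of the one of these that there is most of at the end, in percent of the substrate charged, west

The chair asked what a charge of 0.600 M would do in the new flasks, east and west. I replied at the board that the two runs differ by 1.1 percentage points against a scatter of 1 point per reading, so I would carry one number for both. Winter gives 0.0600 h⁻¹ and dusk 0.0622 h⁻¹, with a mean of 0.0611 h⁻¹. I called this mean κ, the apparent pseudo-first-order constant: the fall per hour in the logarithm of the free substrate share.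

On the first round, κ gave free substrate of 61.3% in east and 48.1% in west. On the second round I put that answer back in. If each substrate takes one reagent, which is my assumption, west needs 0.208 M, about a third of its charge, so κ stood. At its last reading, dusk's target held half of the substrate that had left, and that share, if it is carried over to west, puts west's target near 26.0%, less than its substrate.

The forecast, made separately, named substrate at 62% for east and substrate at 48% for west, holding that “the rate does not depend on the amount of solid”. My east figure was slightly lower.

The flasks gave substrate at 60.3% in east and substrate at 46.8% in west, and this is what ran in them: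

    substrate + partner ⇌ intermediate A (K = 3.40 M⁻¹, k = 4.50 × 10⁻⁴ M⁻¹ s⁻¹)
    substrate + partner → intermediate B (k = 5.40 × 10⁻⁴ M⁻¹ s⁻¹)
    intermediate B → target (k = 1.20 × 10⁻⁴ s⁻¹)
    solid reagent ⇌ partner, rate k4*(cs4 - [partner]) while solid is left; crystals form when [partner] > cs4 (solubility = 39.0 mM, k = 4.40 × 10⁻⁴ s⁻¹)
    substrate + intermediate B → side product (k = 6.80 × 10⁻⁵ M⁻¹ s⁻¹)

West still held 62.3% of its own solid reagent charge at 12.0 h. The same flask read at 20 h gives another answer. There κ gives 29.5% free substrate and the flask holds 28.0%, while target stands first at 50.9%.

The data stem from a simulated flask with constants of no real substance; scatter was added.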